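## Retrosynthetic overview

- Ring numbering used below: C1 = ring ketone next to the carbinol, C2 = carbon bearing the hexadec-14-enoyl group, C3 = enol carbon, C4 and C5 = the two CH2 groups, C6 = the (S)-carbinol carbon.
- Key disconnection: ring bonds C4–C5 and C1–C2 are cut together. This unravels the carbocycle into the acyclic β-diketone (E)-nonadec-17-ene-2,4-dione (its C1 methyl becomes ring C4, its C3 methylene becomes ring C2) and methyl (S)-glycidate (oxirane CH2 = C5, oxirane CH = C6, ester carbon = C1). Forward: dianion γ-attack on the epoxide, then Dieckmann-type Claisen closure in the same flask.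
- Enabling feature: the ring triad C5H2–C6H(OH)–C1(=O) is a 2-hydroxy-acid unit at exactly the oxidation level of a glycidic ester (a 1,3-dielectrophile). Its two neighbours C4 and C2 are the γ- and α-carbons of the 1,3-dicarbonyl formed by C3 and the side-chain ketone (a 1,3-dinucleophile). The only stereocentre, C6, therefore comes intact from the chiral pool.
- The diketone comes from γ-alkylation of the acetylacetone dianion with (E)-14-bromotetradec-2-ene. That bromide comes from a one-pot hydroboration/B-alkyl Suzuki coupling of 11-bromoundec-1-ene with (E)-1-bromoprop-1-ene, which fixes the E olefin.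
- Ring order: the single carbocycle is formed last; the key step should deliver the target itself, without protecting groups.

Key step: step 3

Remark: the target is treated as the drawn C3-enol tautomer of (4S)-2-[(E)-hexadec-14-enoyl]-4-hydroxycyclohexane-1,3-dione, and metalated forms of a numbered compound (enolates, dianions, alkoxides) are counted as that compound and not numbered separately.

## Route

Step 1
Reactants: 1 11-bromoundec-1-ene; 2 (E)-1-bromoprop-1-ene
Product: 4 (E)-14-bromotetradec-2-ene, via 9-(11-bromoundecyl)-9-borabicyclo[3.3.1]nonane 3 (not isolated)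
Conditions: 9-BBN, THF, 0 → 23 °C; then 2 (1.3 equiv), Pd(dppf)Cl2 (3 mol %), K3PO4 (3 M aq), DMF, 50 °C
Reagents that add atoms: none
Why: Anti-Markovnikov hydroboration of the terminal olefin with 9-BBN followed by B-alkyl Suzuki–Miyaura coupling should join the primary alkylborane to the alkenyl bromide with retention of the E geometry, the zerovalent palladium–dppf catalyst inserting into the C(sp2)–Br bond much faster than into the primary alkyl bromide, which is carried through untouched.

Step 2
Reactants: 5 pentane-2,4-dione (acetylacetone); 4 (E)-14-bromotetradec-2-ene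
Product: 6 (E)-nonadec-17-ene-2,4-dione
Conditions: 5 (1.5 equiv), NaH, THF, 0 °C; n-BuLi, 0 °C; then 4, 0 → 23 °C; then 1 M HCl
Reagents that add atoms: none
Why: Hauser-type γ-alkylation of a 1,3-diketone dianion: the terminal carbanion is by far the most nucleophilic site and should displace the primary bromide by SN2, and because acetylacetone is symmetric only one C-alkylation product can form.

Step 3
Reactants: 6 (E)-nonadec-17-ene-2,4-dione; 7 methyl (S)-oxirane-2-carboxylate (methyl (S)-glycidate)
Product: 9 (6S)-2-[(14E)-hexadec-14-enoyl]-3,6-dihydroxycyclohex-2-en-1-one (the target), via methyl (2S,20E)-2-hydroxy-5,7-dioxodocos-20-enoate 8 (not isolated)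
Conditions: NaH, THF, 0 °C; n-BuLi, −78 → 0 °C; then 7 (1.2 equiv), BF3·OEt2 (1.2 equiv), −78 °C; then KOtBu (3 equiv), −78 → 23 °C; then 1 M HCl, 0 °C
Reagents that add atoms: none
Why: Proposed new method: the sodium/lithium 1,3-dianion of 6, metalated at the C1 methyl, should open the BF3-activated oxirane of 7 at its CH2 carbon by SN2 attack (ring bond C4–C5) to give the O-borylated alkoxide/diketonate form of 8; once KOtBu has taken up the boron and the mixture warms, the central diketonate carbon should add to the adjacent methyl ester and expel methoxide (Dieckmann-type Claisen condensation, ring bond C1–C2), the closure being pulled forward by formation of the far less basic cyclic triketonate. The closest known reactions are the BF3·OEt2-promoted γ-alkylation of 1,3-dicarbonyl dianions by terminal epoxides, the alkoxide-induced cyclisation of 5,7-dioxo esters to 2-acylcyclohexane-1,3-diones, and the one-pot Michael–Claisen [3+3] route from ketone enolates and acrylates to cyclohexane-1,3-diones; what is new is their merger on a glycidic ester, in which the epoxide takes the role of the Michael acceptor. The one ring closes in a 6-exo-trig (enolendo) mode at the ester carbonyl. No stereocentre is created: C6 is carried over from 7, because substitution takes place at the neighbouring CH2 and the carbinol carbon, flanked by an alkoxide, should not be deprotonated before or after ring closure. The step needs the carbanion to choose the epoxide carbon over the ester carbonyl of 7, which Lewis-acid activation of the strained ring at −78 °C (where acylation of such dianions by esters is expected to be slow) and the unhindered primary oxirane carbon should secure, and it needs metalation of 6 at the C1 methyl rather than the C5 methylene, which follows the established order of secondary ionisation of β-diketones (CH3 before CH2). C- over O-acylation in the closure should follow from the six-membered transition state and the stability of the triketonate.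

## Compound list

1 | 11-bromoundec-1-ene | C=CCCCCCCCCCBr | starting material
2 | (E)-1-bromoprop-1-ene | C/C=C/Br | starting material
3 | 9-(11-bromoundecyl)-9-borabicyclo[3.3.1]nonane | BrCCCCCCCCCCCB1C2CCCC1CCC2 | intermediate
4 | (E)-14-bromotetradec-2-ene | C/C=C/CCCCCCCCCCCBr | intermediate
5 | pentane-2,4-dione (acetylacetone) | CC(=O)CC(C)=O | starting material
6 | (E)-nonadec-17-ene-2,4-dione | CC(=O)CC(=O)CCCCCCCCCCCC/C=C/C | intermediate
7 | methyl (S)-oxirane-2-carboxylate (methyl (S)-glycidate) | COC(=O)[C@@H]1CO1 | starting material
8 | methyl (2S,20E)-2-hydroxy-5,7-dioxodocos-20-enoate (formed as its O-borylated alkoxide/enolate salt) | COC(=O)[C@@H](O)CCC(=O)CC(=O)CCCCCCCCCCCC/C=C/C | intermediate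
9 | (6S)-2-[(14E)-hexadec-14-enoyl]-3,6-dihydroxycyclohex-2-en-1-one (CNP0389589.1) | C/C=C/CCCCCCCCCCCCC(=O)C1=C(O)CC[C@H](O)C1=O | target

## Step count and risks

Total step count: 3. Longest linear sequence: 3 steps (1 → 4 → 6 → 9).

Steps most likely to fail:

**Step 3 (key step, proposed new method).** What may go wrong: acylation of the dianion at the ester carbonyl of the glycidate in competition with epoxide opening; retention of boron on the diketonate so that the Claisen closure stalls and the open hydroxy diketone closes through oxygen to an alkylidene tetrahydrofuran on work-up; partial metalation at the C5 methylene, leading to a branched isomer.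

Fallback (known reaction types only; the ring is built first and the acyl chain attached last): it sets out from 7, also uses bromide 4, and comes back to the route at 9.
- Copper-catalysed opening of 7 with allylmagnesium bromide (CH2=CHCH2MgBr, CuI cat., THF, −78 → −40 °C) at the oxirane CH2 should give methyl (S)-2-hydroxyhex-5-enoate F1.
- Silylation (TBSCl, imidazole, DMF) should give methyl (S)-2-[(tert-butyldimethylsilyl)oxy]hex-5-enoate F2.
- Wacker oxidation (PdCl2, CuCl, O2, DMF/H2O) should give methyl (S)-2-[(tert-butyldimethylsilyl)oxy]-5-oxohexanoate F3.
- Dieckmann cyclisation from the methyl-ketone enolate (LiN(SiMe3)2, THF, −78 → 0 °C) should give (S)-4-[(tert-butyldimethylsilyl)oxy]cyclohexane-1,3-dione F4.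
- In parallel, malonic ester alkylation with 4 (diethyl malonate, NaOEt, EtOH, reflux) should give diethyl 2-[(E)-tetradec-12-en-1-yl]malonate F5; saponification and decarboxylation (KOH, aq EtOH; then HCl, heat) should give (E)-hexadec-14-enoic acid F6.
- DCC/DMAP coupling of F4 with F6 in CH2Cl2, with DMAP-mediated O-to-C acyl migration, should give (6S)-6-[(tert-butyldimethylsilyl)oxy]-2-[(14E)-hexadec-14-enoyl]-3-hydroxycyclohex-2-en-1-one F7.
- HF·pyridine in THF should release 9.

**Step 1.** What may go wrong: loss of the alkyl bromide terminus under the warm aqueous base (hydrolysis, or competing oxidative addition), olefin migration after β-hydride elimination from the alkylpalladium intermediate, or erosion of the E geometry.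

Fallback (the E olefin is set by anti-reduction of an alkyne instead of by cross-coupling): it sets out from 1 and comes back at 4.
- Hydroboration–oxidation of 1 (9-BBN, THF; then NaBO3·4H2O) should give 11-bromoundecan-1-ol F8.
- Alkylation of 1-propynyllithium (LiC≡CCH3, 2.5 equiv, THF/DMPU, −20 → 23 °C) should give tetradec-12-yn-1-ol F9.
- Dissolving-metal reduction (Na, NH3(l)/THF, −33 °C) should give (E)-tetradec-12-en-1-ol F10.
- Appel bromination (CBr4, PPh3, CH2Cl2) should return 4.

**Step 2.** What may go wrong: O-alkylation or double alkylation of the dianion, or base-induced loss of HBr from the bromide.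

Fallback (a masked β-diketone is alkylated as a monoanion): it sets out from 4 and comes back at 6.
- 3,5-Dimethylisoxazole is lithiated at its C5 methyl group (n-BuLi, THF, −78 °C) and alkylated with 4 to give 3-methyl-5-[(E)-pentadec-13-en-1-yl]isoxazole F11.
- Reductive N–O cleavage with Mo(CO)6 in wet MeCN, which should leave the olefin alone, should give (2Z,17E)-2-aminononadeca-2,17-dien-4-one F12.
- Hydrolysis (1 M HCl, THF) should give 6.

## Further compounds

F1 | step 3 | methyl (S)-2-hydroxyhex-5-enoate | COC(=O)[C@@H](O)CCC=C
F2 | step 3 | methyl (S)-2-[(tert-butyldimethylsilyl)oxy]hex-5-enoate | COC(=O)[C@@H](O[Si](C)(C)C(C)(C)C)CCC=C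
F3 | step 3 | methyl (S)-2-[(tert-butyldimethylsilyl)oxy]-5-oxohexanoate | COC(=O)[C@@H](O[Si](C)(C)C(C)(C)C)CCC(C)=O
F4 | step 3 | (S)-4-[(tert-butyldimethylsilyl)oxy]cyclohexane-1,3-dione | O=C1CC(=O)[C@@H](O[Si](C)(C)C(C)(C)C)CC1
F5 | step 3 | diethyl 2-[(E)-tetradec-12-en-1-yl]malonate | CCOC(=O)C(CCCCCCCCCCC/C=C/C)C(=O)OCC
F6 | step 3 | (E)-hexadec-14-enoic acid | C/C=C/CCCCCCCCCCCCC(=O)O
F7 | step 3 | (6S)-6-[(tert-butyldimethylsilyl)oxy]-2-[(14E)-hexadec-14-enoyl]-3-hydroxycyclohex-2-en-1-one | C/C=C/CCCCCCCCCCCCC(=O)C1=C(O)CC[C@H](O[Si](C)(C)C(C)(C)C)C1=O
F8 | step 1 | 11-bromoundecan-1-ol | OCCCCCCCCCCCBr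
F9 | step 1 | tetradec-12-yn-1-ol | CC#CCCCCCCCCCCCO
F10 | step 1 | (E)-tetradec-12-en-1-ol | C/C=C/CCCCCCCCCCCO
F11 | step 2 | 3-methyl-5-[(E)-pentadec-13-en-1-yl]isoxazole | Cc1cc(CCCCCCCCCCCC/C=C/C)on1
F12 | step 2 | (2Z,17E)-2-aminononadeca-2,17-dien-4-one | C/C(N)=C/C(=O)CCCCCCCCCCCC/C=C/C
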